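## Analysis of the target

- The target is an abietane diterpenoid, 2α-acetoxy-20-deoxocarnosol (abietane numbering C1–C20 is used throughout). Ring A is the cyclohexane C1–C5/C10, ring B is C5–C10, and ring C is the arene C8, C9, C11–C14 with a catechol at C11/C12 and isopropyl at C13.
- C20 is linked through oxygen to benzylic C7, so ring B and the C7–O–C20–C10 bridge form a 2-oxabicyclo[2.2.2]octene that is benzo-fused at C8–C9.
- There are four stereocentres: quaternary C10 (R), C5 (S), C7 (S) and C2 (S). C7 and C10 are tied together by the bridge, H5 is anti to C20 (trans A/B fusion), and the 2α-acetoxy group is equatorial on ring A.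
- The sensitive groups are the air-sensitive catechol, the secondary acetate (base, hydride), and the benzylic C7–O ether para to the C12 oxygen (acid ionisation, hydrogenolysis).
- The difficulties are the quaternary C10 between the arene, the bridge and C5 (which sits next to the gem-dimethyl C4), the C2 oxygen with no neighbouring functionality, and a deprotection that must spare acetate and bridge.
- The feature the strategy uses: the oxabicycle is the formal [4+2] adduct of a 2-benzopyrylium ion (O, C7, C8, C9, C10, C20) with the C5=C6 alkene, and ring A (C1–C4) is exactly the tether that holds this alkene on C10.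

## Retrosynthetic reasoning

**25 ⇒ 24.** Only the catechol is masked in 24, as a cyclic isopropylidene ketal. This ketal has no C–H that the earlier organolithium steps could remove, it keeps the oxygen peri to C10 small, and aqueous acid releases it without touching the acetate.

**24 ⇒ 21 (key disconnection).** The bonds C6–C7 and C5–C10 are cut and one hydride is moved from C20 back to C7. Compound 21 is then an isomer of 24: a flat 1H-isochromene carrying an acyclic chain, with C2 as its only stereocentre. These two bonds create ring A, ring B, the quaternary C10 and the C5/C7/C10 triad in one operation, and the oxygen bridge is already present as the pyran oxygen. The forward reaction must abstract hydride at C7 to give benzopyrylium ion 22, run the intramolecular [4+2] to oxocarbenium ion 23, and return hydride to C20.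

**21 ⇒ 14 + 18.** The C10–C1 bond is cut, giving vinyl bromide 14 (as vinyllithium 19) and epoxide 18. The chain is attached only after C7 and C20 have their final oxidation levels, and the alkoxide 20 is acetylated at once. A free C2 hydroxyl would otherwise add to the enol ether, or form a five-membered lactol or lactone with any C20 carbonyl.

**14 ⇒ 11 ⇒ 9.** The vinyl bromide comes from isocoumarin 9 by bromination of its enol-lactone double bond (11). The lactone carbonyl (C7) is then reduced to CH2 through lactolate 12 and benzopyrylium ion 13.

**9 ⇒ 6.** The C10–C20 bond and the lactone C–O bond are cut. Lateral lithiation of o-toluamide 6 (benzyllithium 7), formylation to aldehyde 8 and enol lactonisation build the pyranone ring.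

**6 ⇒ 4 ⇒ 3 ⇒ 1.** The amide carbon (C7) enters at the bromine of 4 through aryllithium 5. The second phenolic oxygen (C11) is placed ortho to the phenol of 1 through o-quinone 2. In 4-bromothymol 1 the methyl is C10, the bromine marks C8, the hydroxyl is the C12 oxygen and the isopropyl group is already on C13, so every ring position is fixed by the starting material.

**18 ⇒ 15 + 16.** The C3–C4 bond is cut. The tertiary terminus of prenyl Grignard reagent 16 opens (S)-epichlorohydrin 15 (chloromagnesium alkoxide 17), which delivers the gem-dimethyl carbon, the vinyl group and the C2 stereocentre in one step.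

## Alternatives that were turned down

**Alternative 1:** the textbook disconnection, C4–C5 and C9–C10 by cationic polyene cyclisation.
- Forward: the aryl-terminated diene A1 cyclises to the tricycle A2, followed by benzylic C7 oxidation and ether closure.
- Turned down: the cyclisation brings no oxygen to C2. An oxygen placed at C2 in A1 would sit β to the initiating C4 cation and deactivate it, and an epoxide initiator oxygenates C3 instead.
- After the cyclisation only undirected C–H oxidation is left for C2, and that would attack benzylic C7 and the electron-rich arene first.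
- Absolute control would also need a chiral initiator, and the C7–O bridge and the C2 problem would add many steps after A2.

**Alternative 2:** C7–C8 and C7–O by an oxa-Pictet–Spengler closure of ring B.
- Forward: the hydroxy aldehyde A3 condenses (C20–OH with the C7 aldehyde) and the oxocarbenium ion closes onto C8, para to the C12 oxygen.
- Turned down: the key step forms one C–C bond and no independent stereocentre.
- A3 already contains ring A with three stereocentres, including the aryl-bearing quaternary C10 next to C5 and the gem-dimethyl C4. Making that centre enantioselectively is the real problem and would cost more steps than the whole route below.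

**Alternative 3:** both aryl–carbon bonds (C7–C8, C9–C10) by an aryne [4+2].
- Forward: the aryne from silyl triflate A4 adds to the bicyclic 2H-pyran A5 to give the bridged diene A6, then the C5=C6 bond is hydrogenated.
- Turned down on regiochemistry: the methoxy group next to the triple bond directs the nucleophilic diene terminus (C10, remote from the pyran oxygen) to the aryne carbon meta to it (C8). The target needs C10 on C9.
- A5 is in equilibrium with its ring-opened dienal.
- Nothing directs hydrogen to the arene-facing side of the C5=C6 bond of A6, so the cis A/B isomer is expected.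

Key step: step 9

Assumption: 4-bromothymol (1), (S)-epichlorohydrin (15) and prenylmagnesium chloride solution (16) are taken as commercial; all atoms are numbered as in abietane.

## Route

Step 1
Reactants: 1 4-bromo-5-methyl-2-(propan-2-yl)phenol (4-bromothymol)
Product: 3 4-bromo-3-methyl-6-(propan-2-yl)benzene-1,2-diol, via o-quinone 2 (not isolated)
Conditions: IBX, DMF, 25 °C; then Na2S2O4 (aq.)
Reagents that add atoms: 2-iodoxybenzoic acid (IBX), O=C1OI(=O)(O)c2ccccc12
Why: IBX-mediated ortho-oxygenation of a phenol: the phenol binds to iodine and oxygen is delivered to the only free ortho carbon (C11; the other ortho carbon bears the isopropyl group), giving o-quinone 2, which dithionite reduces in the same flask to catechol 3.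

Step 2
Reactants: 3 4-bromo-3-methyl-6-(propan-2-yl)benzene-1,2-diol
Product: 4 5-bromo-2,2,4-trimethyl-7-(propan-2-yl)-1,3-benzodioxole
Conditions: 2,2-dimethoxypropane, TsOH·H2O (cat.), toluene, reflux, 4 Å molecular sieves
Reagents that add atoms: 2,2-dimethoxypropane, COC(C)(C)OC
Why: Acid-catalysed transketalisation closes the five-membered aryl ketal, which has no C–H acidic toward the later organolithium steps, keeps the C11 oxygen tied back, and is cleaved by aqueous acid at the end.

Step 3
Reactants: 4 5-bromo-2,2,4-trimethyl-7-(propan-2-yl)-1,3-benzodioxole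
Product: 6 N,N-diethyl-2,2,4-trimethyl-7-(propan-2-yl)-1,3-benzodioxole-5-carboxamide, via aryllithium 5 (not isolated)
Conditions: n-BuLi, THF, −78 °C; then Et2NCOCl, −78 → 0 °C
Reagents that add atoms: N,N-diethylcarbamoyl chloride, CCN(CC)C(Cl)=O
Why: Bromine–lithium exchange is faster than any deprotonation at −78 °C and gives aryllithium 5 at C8 only; acylation by the carbamoyl chloride stops at the tertiary amide, which is the directing group for step 4 and supplies C7.

Step 4
Reactants: 6 N,N-diethyl-2,2,4-trimethyl-7-(propan-2-yl)-1,3-benzodioxole-5-carboxamide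
Product: 9 5,6-(isopropylidenedioxy)-7-(propan-2-yl)-1H-isochromen-1-one, via benzyllithium 7 (not isolated), via aldehyde 8 (not isolated)
Conditions: LiN(i-Pr)2, THF, −78 °C; DMF, −78 → 0 °C; then AcOH, 100 °C
Reagents that add atoms: N,N-dimethylformamide, CN(C)C=O
Why: Lateral lithiation: the amide carbonyl and the flanking dioxole oxygen direct the base to the benzylic methyl (C10); formylation gives arylacetaldehyde 8 (C20), whose enol acylates on the amide under acid (6-exo-trig enol lactonisation, loss of diethylamine) to give isocoumarin 9.

Step 5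
Reactants: 9 5,6-(isopropylidenedioxy)-7-(propan-2-yl)-1H-isochromen-1-one
Product: 11 4-bromo-5,6-(isopropylidenedioxy)-7-(propan-2-yl)-1H-isochromen-1-one, via dibromide 10 (not isolated)
Conditions: Br2, CH2Cl2, 0 °C; then Et3N, 0 → 25 °C
Reagents that add atoms: bromine, BrBr
Why: Electrophilic bromination–dehydrobromination of the enol-lactone double bond puts bromine on its nucleophilic β-carbon (C10); the arene is deactivated by the lactone carbonyl and its only free position is flanked by the isopropyl group.

Step 6
Reactants: 11 4-bromo-5,6-(isopropylidenedioxy)-7-(propan-2-yl)-1H-isochromen-1-one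
Product: 14 4-bromo-5,6-(isopropylidenedioxy)-7-(propan-2-yl)-1H-isochromene, via aluminium lactolate 12 (not isolated), via bromoisochromenylium ion 13 (not isolated)
Conditions: i-Bu2AlH, CH2Cl2, −78 °C; then Et3SiH, BF3·OEt2, −78 → −20 °C
Reagents that add atoms: none
Why: Lactone-to-cyclic-ether reduction: i-Bu2AlH stops at lactolate 12 at −78 °C, BF3 ionises it to the aromatic ion 13, and the silane delivers hydride to C1 of the ion (ionic hydrogenation at the position that keeps the benzene ring), leaving the vinyl bromide and ketal untouched.

Step 7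
Reactants: 15 (2S)-2-(chloromethyl)oxirane ((S)-epichlorohydrin); 16 (3-methylbut-2-en-1-yl)magnesium chloride (prenylmagnesium chloride)
Product: 18 (2S)-2-(2,2-dimethylbut-3-en-1-yl)oxirane, via chloromagnesium alkoxide 17 (not isolated)
Conditions: THF, −30 → 0 °C; then NaOH (aq.), Et2O, 25 °C
Reagents that add atoms: none
Why: Grignard addition with allylic transposition (SE2′): the tertiary γ-carbon of the prenyl reagent opens the epoxide at its unsubstituted carbon, and base then closes a new epoxide onto the chloride-bearing carbon (Williamson-type); no bond to the stereocentre is broken, so the (S) centre of the chiral pool becomes C2.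

Step 8
Reactants: 14 4-bromo-5,6-(isopropylidenedioxy)-7-(propan-2-yl)-1H-isochromene; 18 (2S)-2-(2,2-dimethylbut-3-en-1-yl)oxirane
Product: 21 (2S)-1-[5,6-(isopropylidenedioxy)-7-(propan-2-yl)-1H-isochromen-4-yl]-4,4-dimethylhex-5-en-2-yl acetate, via vinyllithium 19 (not isolated), via lithium alkoxide 20 (not isolated)
Conditions: t-BuLi (2 equiv), Et2O, −78 °C; BF3·OEt2 then 18, −78 °C; then Ac2O, Et3N, DMAP, −78 → 25 °C
Reagents that add atoms: acetic anhydride, CC(=O)OC(C)=O
Why: Bromine–lithium exchange gives vinyllithium 19 (β-elimination would need a ring alkyne and cannot occur); the BF3-activated epoxide is opened at its primary carbon (organolithium epoxide opening, C10–C1 bond), and alkoxide 20 is O-acetylated in the flask so that a free C2 hydroxyl never meets the acid-sensitive enol ether; the stereocentre is not touched.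

Step 9
Reactants: 21 (2S)-1-[5,6-(isopropylidenedioxy)-7-(propan-2-yl)-1H-isochromen-4-yl]-4,4-dimethylhex-5-en-2-yl acetate
Product: 24 (2S,5S,7S,10R)-11,12-(isopropylidenedioxy)-7,20-epoxyabieta-8,11,13-trien-2-yl acetate, via isochromenylium salt 22 (not isolated), via oxocarbenium salt 23 (not isolated)
Conditions: Ph3CBF4 (1.05 equiv), ClCH2CH2Cl, 0 → 50 °C; then Et3SiH, −40 → 0 °C
Reagents that add atoms: none
Why: The trityl cation abstracts hydride from C7 of 21 (benzylic and α to oxygen) because this gives the aromatic 2-benzopyrylium ion 22, whose C7=C8–C9=C10 unit (an o-quinodimethane held s-cis by the O–C20 bridge) adds the tethered C5=C6 alkene in an inverse-electron-demand intramolecular [4+2] cycloaddition (bonds C6–C7 and C5–C10), restoring the benzene ring and leaving oxocarbenium ion 23, which the silane reduces at C20. The closest known reaction types are the inter- and intramolecular [4+2] cycloadditions of isochromenylium ions with alkenes, the oxidation of 1H-isochromenes to such ions by trityl salts, and the ionic hydrogenation of oxocarbenium ions. Ring A closes through the four-atom tether C1–C4 as a six-membered ring in a chair-like transition state (type 1 intramolecular Diels–Alder reaction, helped by the gem-dimethyl group), ring B is the six-membered ring of the cycloaddition itself, and the oxygen bridge is carried in from the pyrylium ring. Regiochemistry is fixed by the tether and matches the polarisation (nucleophilic terminal C6 to electrophilic C7, developing positive charge at C5 to C10). C7 and C10 are set cis by suprafacial addition across the planar diene, and C5 is set by the side on which the tether folds: the side of the small C20–H is open while the other side is blocked by the peri oxygen on C11, so C4 ends gauche to C20 and H5 anti to C20 (trans A/B). The absolute sense comes from C2: only one face of the cation lets the acetoxy group sit equatorial in the chair and avoid a 1,3-diaxial clash with the axial methyl on C4, which gives the 5S,7S,10R product. The step needs hydride abstraction at C7 only (the one doubly activated C–H), and it needs 23 to be reduced before its benzylic C7–O bond opens, which the low-temperature silane quench is meant to secure.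

Step 10
Reactants: 24 (2S,5S,7S,10R)-11,12-(isopropylidenedioxy)-7,20-epoxyabieta-8,11,13-trien-2-yl acetate
Product: 25 (2S,5S,7S,10R)-11,12-dihydroxy-7,20-epoxyabieta-8,11,13-trien-2-yl acetate
Conditions: CF3CO2H–H2O (95:5), 25 °C, argon
Reagents that add atoms: none
Why: Acid-catalysed ketal hydrolysis through the aryloxy-stabilised carbocation frees the catechol; the secondary acetate is stable to this acid at room temperature, and any reversible ionisation at benzylic C7 can only re-close to the same bridged ether because the C20 oxygen is held on the β face.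

## Compound list

1 | 4-bromo-5-methyl-2-(propan-2-yl)phenol (4-bromothymol) | Cc1cc(O)c(C(C)C)cc1Br | starting material
2 | 4-bromo-3-methyl-6-(propan-2-yl)cyclohexa-3,5-diene-1,2-dione | CC1=C(Br)C=C(C(C)C)C(=O)C1=O | intermediate
3 | 4-bromo-3-methyl-6-(propan-2-yl)benzene-1,2-diol | Cc1c(O)c(O)c(C(C)C)cc1Br | intermediate
4 | 5-bromo-2,2,4-trimethyl-7-(propan-2-yl)-1,3-benzodioxole | Cc1c(Br)cc(C(C)C)c2OC(C)(C)Oc12 | intermediate
5 | [2,2,4-trimethyl-7-(propan-2-yl)-1,3-benzodioxol-5-yl]lithium | [Li]c1cc(C(C)C)c2OC(C)(C)Oc2c1C | intermediate
6 | N,N-diethyl-2,2,4-trimethyl-7-(propan-2-yl)-1,3-benzodioxole-5-carboxamide | CCN(CC)C(=O)c1cc(C(C)C)c2OC(C)(C)Oc2c1C | intermediate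
7 | {[5-(diethylcarbamoyl)-2,2-dimethyl-7-(propan-2-yl)-1,3-benzodioxol-4-yl]methyl}lithium | [Li]Cc1c(C(=O)N(CC)CC)cc(C(C)C)c2OC(C)(C)Oc12 | intermediate
8 | N,N-diethyl-2,2-dimethyl-4-(2-oxoethyl)-7-(propan-2-yl)-1,3-benzodioxole-5-carboxamide | CCN(CC)C(=O)c1cc(C(C)C)c2OC(C)(C)Oc2c1CC=O | intermediate
9 | 5,6-(isopropylidenedioxy)-7-(propan-2-yl)-1H-isochromen-1-one | O=C1OC=Cc2c3OC(C)(C)Oc3c(C(C)C)cc12 | intermediate
10 | 3,4-dibromo-5,6-(isopropylidenedioxy)-7-(propan-2-yl)-3,4-dihydro-1H-isochromen-1-one (racemic) | O=C1OC(Br)C(Br)c2c3OC(C)(C)Oc3c(C(C)C)cc12 | intermediate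
11 | 4-bromo-5,6-(isopropylidenedioxy)-7-(propan-2-yl)-1H-isochromen-1-one | O=C1OC=C(Br)c2c3OC(C)(C)Oc3c(C(C)C)cc12 | intermediate
12 | 4-bromo-1-[(diisobutylalumanyl)oxy]-5,6-(isopropylidenedioxy)-7-(propan-2-yl)-1H-isochromene (racemic) | CC(C)C[Al](CC(C)C)OC1OC=C(Br)c2c3OC(C)(C)Oc3c(C(C)C)cc12 | intermediate
13 | 4-bromo-5,6-(isopropylidenedioxy)-7-(propan-2-yl)isochromenylium ion | Brc1c[o+]cc2cc(C(C)C)c3OC(C)(C)Oc3c12 | intermediate
14 | 4-bromo-5,6-(isopropylidenedioxy)-7-(propan-2-yl)-1H-isochromene | BrC1=COCc2cc(C(C)C)c3OC(C)(C)Oc3c12 | intermediate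
15 | (2S)-2-(chloromethyl)oxirane ((S)-epichlorohydrin) | ClC[C@@H]1CO1 | starting material
16 | (3-methylbut-2-en-1-yl)magnesium chloride (prenylmagnesium chloride) | CC(C)=CC[Mg]Cl | starting material
17 | chloromagnesium (2S)-1-chloro-4,4-dimethylhex-5-en-2-olate | C=CC(C)(C)C[C@H](O[Mg]Cl)CCl | intermediate
18 | (2S)-2-(2,2-dimethylbut-3-en-1-yl)oxirane | C=CC(C)(C)C[C@H]1CO1 | intermediate
19 | [5,6-(isopropylidenedioxy)-7-(propan-2-yl)-1H-isochromen-4-yl]lithium | [Li]C1=COCc2cc(C(C)C)c3OC(C)(C)Oc3c12 | intermediate
20 | lithium (2S)-1-[5,6-(isopropylidenedioxy)-7-(propan-2-yl)-1H-isochromen-4-yl]-4,4-dimethylhex-5-en-2-olate | [Li]O[C@@H](CC(C)(C)C=C)CC1=COCc2cc(C(C)C)c3OC(C)(C)Oc3c12 | intermediate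
21 | (2S)-1-[5,6-(isopropylidenedioxy)-7-(propan-2-yl)-1H-isochromen-4-yl]-4,4-dimethylhex-5-en-2-yl acetate | CC(=O)O[C@@H](CC(C)(C)C=C)CC1=COCc2cc(C(C)C)c3OC(C)(C)Oc3c12 | intermediate
22 | 4-[(2S)-2-acetoxy-4,4-dimethylhex-5-en-1-yl]-5,6-(isopropylidenedioxy)-7-(propan-2-yl)isochromenylium tetrafluoroborate | CC(=O)O[C@@H](CC(C)(C)C=C)Cc1c[o+]cc2cc(C(C)C)c3OC(C)(C)Oc3c12.F[B-](F)(F)F | intermediate
23 | (2S,5S,7S,10R)-2-acetoxy-11,12-(isopropylidenedioxy)-7,20-epoxyabieta-8,11,13-trien-20-ylium tetrafluoroborate (oxocarbenium ion, O=C20) | CC(=O)O[C@H]1CC(C)(C)[C@@H]2C[C@@H]3[O+]=C[C@@]2(C1)c1c3cc(C(C)C)c2OC(C)(C)Oc12.F[B-](F)(F)F | intermediate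
24 | (2S,5S,7S,10R)-11,12-(isopropylidenedioxy)-7,20-epoxyabieta-8,11,13-trien-2-yl acetate | CC(=O)O[C@H]1CC(C)(C)[C@@H]2C[C@@H]3OC[C@@]2(C1)c1c3cc(C(C)C)c2OC(C)(C)Oc12 | intermediate
25 | (2S,5S,7S,10R)-11,12-dihydroxy-7,20-epoxyabieta-8,11,13-trien-2-yl acetate | CC(=O)O[C@H]1CC(C)(C)[C@@H]2C[C@@H]3OC[C@@]2(C1)c1c3cc(C(C)C)c(O)c1O | target

## Step count and least certain steps

Total step count: 10. Longest linear sequence: 9 steps (steps 1–6, 8, 9 and 10, from 1); step 7 is a one-step side branch.

**Step 9 (key step).** The most likely failure is premature opening of the bridged cation: heterolysis of the benzylic C7–O bond of 23 (the resulting cation is stabilised by the C12 oxygen) followed by loss of a proton from C6 before the hydride arrives. This is the usual fate of benzopyrylium–alkene adducts. A slow cycloaddition, because two donor oxygens stabilise 22, would make this worse by requiring more heat. The fallback accepts the opening and uses it. It sets out from 21: Ph3CBF4 and then 2,6-di-tert-butyl-4-methylpyridine in warm ClCH2CH2Cl should drive the same cycloaddition through ring opening to the ring-opened styrenyl aldehyde F1. NaBH4 in MeOH at 0 °C should reduce this to the primary alcohol F2 without touching the acetate. Catalytic camphorsulfonic acid in CH2Cl2 should then protonate the electron-rich styrene at C6, and the C20 hydroxyl should capture the C7 cation (Markovnikov hydroalkoxylation). The fallback returns to the route at 24.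

**Step 8.** The most likely failure is loss of the hindered vinyllithium 19 by proton capture, or attack of BF3 on the enol ether, before the epoxide is opened, giving low conversion. The fallback replaces carbanion chemistry by a nickel-catalysed reductive cross-electrophile coupling. It sets out from 14 and 18: NiBr2(dme), 4,4′-di-tert-butyl-2,2′-bipyridine, NaI and Mn powder in DMPU should open the epoxide at its terminal carbon through the iodohydrin and join it to the vinyl bromide, giving the homoallylic alcohol F3. Ac2O and pyridine then return to the route at 21.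

**Step 10.** The most likely failure is partial solvolysis of the C2 acetate, together with slow ketal cleavage and reversible opening of the benzylic ether, under the strong acid an aryl ketal needs. The fallback gives up the acetate and restores it by differential ester reactivity. It sets out from 24: 3 M HCl in THF–H2O at 60 °C should remove both ketal and acetate under equilibrating conditions, in which the bridge re-closes, to give the triol F4. Ac2O, pyridine and DMAP give the triacetate F5. Hydrazine hydrate (2.2 equiv) in THF–MeOH at 0 °C should cleave only the two aryl acetates, returning to the route at 25.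

**Step 1.** The most likely failure is decay of o-quinone 2 (tautomerisation to a quinone methide through the flanking methyl, or dimerisation) before it is reduced, or sluggish oxidation because of the bromine. The fallback sets out from 1: ortho-formylation with MgCl2, Et3N and paraformaldehyde in MeCN at reflux should give the salicylaldehyde F6, and Dakin oxidation (H2O2, NaOH) returns to the route at 3.

## Further compounds

F1 | step 9 | (2S,5S,10R)-11,12-(isopropylidenedioxy)-20-oxoabieta-6,8,11,13-tetraen-2-yl acetate | CC(=O)O[C@H]1CC(C)(C)[C@@H]2C=Cc3cc(C(C)C)c4OC(C)(C)Oc4c3[C@]2(C1)C=O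
F2 | step 9 | (2S,5S,10R)-20-hydroxy-11,12-(isopropylidenedioxy)abieta-6,8,11,13-tetraen-2-yl acetate | CC(=O)O[C@H]1CC(C)(C)[C@@H]2C=Cc3cc(C(C)C)c4OC(C)(C)Oc4c3[C@]2(C1)CO
F3 | step 8 | (2S)-1-[5,6-(isopropylidenedioxy)-7-(propan-2-yl)-1H-isochromen-4-yl]-4,4-dimethylhex-5-en-2-ol | O[C@@H](CC(C)(C)C=C)CC1=COCc2cc(C(C)C)c3OC(C)(C)Oc3c12
F4 | step 10 | (2S,5S,7S,10R)-7,20-epoxyabieta-8,11,13-triene-2,11,12-triol | O[C@H]1CC(C)(C)[C@@H]2C[C@@H]3OC[C@@]2(C1)c1c3cc(C(C)C)c(O)c1O
F5 | step 10 | (2S,5S,7S,10R)-7,20-epoxyabieta-8,11,13-triene-2,11,12-triyl triacetate | CC(=O)O[C@H]1CC(C)(C)[C@@H]2C[C@@H]3OC[C@@]2(C1)c1c3cc(C(C)C)c(OC(C)=O)c1OC(C)=O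
F6 | step 1 | 3-bromo-6-hydroxy-2-methyl-5-(propan-2-yl)benzaldehyde | Cc1c(Br)cc(C(C)C)c(O)c1C=O
A1 | alternative 1 | 1-[(3Z)-4-[(benzyloxy)methyl]-8-methylnona-3,7-dien-1-yl]-3,4-dimethoxy-5-(propan-2-yl)benzene | CC(C)=CCC/C(=C/CCc1cc(C(C)C)c(OC)c(OC)c1)COCc1ccccc1
A2 | alternative 1 | (5S,10R)-20-(benzyloxy)-11,12-dimethoxyabieta-8,11,13-triene | C1CC(C)(C)[C@@H]2CCc3cc(C(C)C)c(OC)c(OC)c3[C@]2(C1)COCc1ccccc1
A3 | alternative 2 | 2α-acetoxy-20-hydroxy-11,12-dimethoxy-7,8-secoabieta-8,11,13-trien-7-al | CC(=O)O[C@H]1CC(C)(C)[C@H](CC=O)[C@](CO)(C1)c1ccc(C(C)C)c(OC)c1OC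
A4 | alternative 3 | 3,4-dimethoxy-5-(propan-2-yl)-2-(trimethylsilyl)phenyl trifluoromethanesulfonate | COc1c(OC)c(C(C)C)cc(OS(=O)(=O)C(F)(F)F)c1[Si](C)(C)C
A5 | alternative 3 | (7S)-5,5-dimethyl-5,6,7,8-tetrahydro-1H-isochromen-7-yl acetate | CC(=O)O[C@H]1CC(C)(C)C2=C(C1)COC=C2
A6 | alternative 3 | 2α-acetoxy-11,12-dimethoxy-7β,20-epoxyabieta-5,8,11,13-tetraene | CC(=O)O[C@H]1CC(C)(C)C2=C[C@@H]3OC[C@@]2(C1)c1c3cc(C(C)C)c(OC)c1OC
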